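**Retrosynthetic overview**
1. The last bond made is C5–N. (S)-2-Methylbutylamine displaces the 5-OMe (a vinylogous ester) of the 2-hydroxy-5-methoxyquinone. That quinone comes from a 2,3,5,6-tetramethoxybenzyl group by CAN oxidation and selective saponification.
2. The C11–aryl bond comes from tetramethoxyphenyllithium and a neopentyl decalin aldehyde, followed by Barton–McCombie deoxygenation.
3. The C4 gem-dimethyl group and the C5=C6 alkene arise together by deconjugative double methylation of a Δ4-3-octalone, followed by Wolff–Kishner reduction. The aldehyde is carried as vinyl, then diol acetonide.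
4. Ring A is formed second. The key step is the Michael addition of methyl acetoacetate to the exo-methylene ketone of ring B, followed by aldol condensation and decarboxylation.
5. Ring B is formed first. An organocatalytic Michael addition of propanal to MVK sets C8, and an aldol condensation closes the ring. C9 is set by anti addition of a vinylcopper reagent, and C10 by protonation and equilibration.

Assumption: C-numbers in the "Why" lines follow terpenoid numbering (C4 = CMe2, C5=C6 alkene, C8 = CHMe, C9 = quaternary C, C10 = ring-fusion CH, C11 = CH2 to the quinone). Centres that are epimer mixtures and are destroyed later carry no stereo mark in the SMILES.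

**Step 1**
Reactants: 1 propanal; 2 but-3-en-2-one (methyl vinyl ketone)
Product: 3 (2S)-2-methyl-5-oxohexanal
Conditions: (R)-2-[methoxy(diphenyl)methyl]pyrrolidine (5 mol %), ethyl 3,4-dihydroxybenzoate (20 mol %), neat, 4 °C
Reagents that add atoms: none
Why: In this enamine-catalysed asymmetric Michael addition the CPh2OMe group shields one face of the (E)-enamine of propanal, so the catechol-activated enone is attacked from the open face and C8 is set as S.

**Step 2**
Reactants: 3 (2S)-2-methyl-5-oxohexanal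
Product: 5 (4S)-4-methylcyclohex-2-en-1-one, via (4S)-3-hydroxy-4-methylcyclohexan-1-one 4 (not isolated)
Conditions: LiOH (0.2 equiv), i-PrOH, rt, short contact time
Reagents that add atoms: none
Why: In this intramolecular aldol condensation the methyl ketone attacks the aldehyde and the ketol dehydrates, while mild base and short time keep the C8 centre from racemising.

**Step 3**
Reactants: 5 (4S)-4-methylcyclohex-2-en-1-one
Product: 6 [(3R,4S)-3,4-dimethylcyclohex-1-en-1-yl]oxy(trimethyl)silane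
Conditions: MeMgBr, CuBr·SMe2 (5 mol %), TMSCl, HMPA, THF, −78 °C
Reagents that add atoms: methylmagnesium bromide, C[Mg]Br; chlorotrimethylsilane, C[Si](C)(C)Cl
Why: This copper-catalysed, TMSCl-accelerated conjugate addition traps the enolate regiospecifically as the silyl enol ether; the methyl group enters anti to the C8 methyl, but that centre is erased in step 4.

**Step 4**
Reactants: 6 [(3R,4S)-3,4-dimethylcyclohex-1-en-1-yl]oxy(trimethyl)silane
Product: 7 (4S)-3,4-dimethylcyclohex-2-en-1-one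
Conditions: Pd(OAc)2 (10 mol %), O2 (1 atm), DMSO, rt
Reagents that add atoms: none
Why: In this Saegusa–Ito dehydrogenation (aerobic variant) the palladium enolate at C10 can lose a β-hydride only from C9, so the β-methyl enone forms under neutral conditions that leave C8 untouched.

**Step 5**
Reactants: 7 (4S)-3,4-dimethylcyclohex-2-en-1-one
Product: 8 [(3R,4S)-3-ethenyl-3,4-dimethylcyclohex-1-en-1-yl]oxy(trimethyl)silane
Conditions: CH2=CHMgBr, CuBr·SMe2 (20 mol %), TMSCl, HMPA, THF, −78 °C
Reagents that add atoms: vinylmagnesium bromide, C=C[Mg]Br; chlorotrimethylsilane, C[Si](C)(C)Cl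
Why: In this copper-catalysed conjugate addition the vinyl group enters anti to the neighbouring C8 methyl, which sets quaternary C9 with the two methyls cis, and TMSCl fixes the enolate regiospecifically as C5=C10.

**Step 6**
Reactants: 8 [(3R,4S)-3-ethenyl-3,4-dimethylcyclohex-1-en-1-yl]oxy(trimethyl)silane
Product: 9 (3R,4S)-3-ethenyl-2-(hydroxymethyl)-3,4-dimethylcyclohexan-1-one (C-2 epimers)
Conditions: 37 % aq HCHO, Yb(OTf)3 (10 mol %), THF, rt
Reagents that add atoms: formaldehyde, C=O
Why: In this lanthanide-triflate-catalysed Mukaiyama aldol hydroxymethylation the smallest possible electrophile reacts at the neopentyl C10 of the regiodefined silyl enol ether, and the new centre is flattened in step 7.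

**Step 7**
Reactants: 9 (3R,4S)-3-ethenyl-2-(hydroxymethyl)-3,4-dimethylcyclohexan-1-one
Product: 11 (3R,4S)-3-ethenyl-3,4-dimethyl-2-methylidenecyclohexan-1-one, via [(2R,3S)-2-ethenyl-2,3-dimethyl-6-oxocyclohexyl]methyl methanesulfonate 10 (not isolated)
Conditions: MsCl, Et3N (3 equiv), CH2Cl2, 0 °C to rt; used at once
Reagents that add atoms: methanesulfonyl chloride, CS(=O)(=O)Cl (its atoms stay only in 10)
Why: Mesylation followed by E1cB elimination of the β-mesyloxy ketone gives the exo-methylene ketone, which the flanking quaternary C9 protects from dimerisation.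

**Step 8 (key step)**
Reactants: 11 (3R,4S)-3-ethenyl-3,4-dimethyl-2-methylidenecyclohexan-1-one; 12 methyl 3-oxobutanoate (methyl acetoacetate)
Product: 13 methyl 2-{[(1S,2R,3S)-2-ethenyl-2,3-dimethyl-6-oxocyclohexyl]methyl}-3-oxobutanoate (epimers at the acetoacetate carbon)
Conditions: NaOMe (0.1 equiv), MeOH, 0 °C to rt
Reagents that add atoms: none
Why: This intermolecular Michael addition of the β-keto ester anion to the unhindered exocyclic CH2 forms C1–C2 and joins the four-carbon ring-A unit to ring B without any bond having to be made at the neopentyl carbon, and C10 is set by axial protonation anti to the axial C9 methyl, which is also the equatorial, thermodynamic outcome.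

**Step 9**
Reactants: 13 methyl 2-{[(1S,2R,3S)-2-ethenyl-2,3-dimethyl-6-oxocyclohexyl]methyl}-3-oxobutanoate
Product: 15 (4aR,5R,6S)-5-ethenyl-5,6-dimethyl-4,4a,5,6,7,8-hexahydronaphthalen-2(3H)-one, via methyl (4aR,5R,6S)-5-ethenyl-5,6-dimethyl-2-oxo-2,3,4,4a,5,6,7,8-octahydronaphthalene-3-carboxylate 14 (not isolated)
Conditions: NaOMe (cat.), MeOH, reflux; then 10 % aq KOH, reflux
Reagents that add atoms: none
Why: This second half of a Robinson annulation (aldol condensation, saponification, decarboxylation) leaves C10 epimerisable as the γ-carbon of the enone, and since ring fusion forces C1 to be equatorial on ring B, equilibrium favours (by a modest margin, roughly 4:1 estimated) the isomer with the C8 methyl equatorial and only the C9 methyl axial, so the minor epimer is separated and re-equilibrated.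

**Step 10**
Reactants: 15 (4aR,5R,6S)-5-ethenyl-5,6-dimethyl-4,4a,5,6,7,8-hexahydronaphthalen-2(3H)-one
Product: 16 (4aR,5R,6S)-5-(1,2-dihydroxyethyl)-5,6-dimethyl-4,4a,5,6,7,8-hexahydronaphthalen-2(3H)-one (carbinol epimers)
Conditions: OsO4 (2 mol %), NMO, acetone/H2O, 0 °C to rt
Reagents that add atoms: N-methylmorpholine N-oxide, C[N+]1([O-])CCOCC1; water, O
Why: In this Upjohn dihydroxylation the terminal vinyl group reacts much faster than the electron-poor trisubstituted enone alkene, and the new carbinol centre is cut away in step 14.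

**Step 11**
Reactants: 16 (4aR,5R,6S)-5-(1,2-dihydroxyethyl)-5,6-dimethyl-4,4a,5,6,7,8-hexahydronaphthalen-2(3H)-one
Product: 17 (4aR,5R,6S)-5-(2,2-dimethyl-1,3-dioxolan-4-yl)-5,6-dimethyl-4,4a,5,6,7,8-hexahydronaphthalen-2(3H)-one
Conditions: 2,2-dimethoxypropane, PPTS (5 mol %), CH2Cl2, rt
Reagents that add atoms: 2,2-dimethoxypropane, COC(C)(C)OC
Why: Acetonide formation by transketalisation masks the future aldehyde as a base-stable group before the C5=C6 alkene exists, so no alkene-versus-alkene selectivity is ever needed.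

**Step 12**
Reactants: 17 (4aR,5R,6S)-5-(2,2-dimethyl-1,3-dioxolan-4-yl)-5,6-dimethyl-4,4a,5,6,7,8-hexahydronaphthalen-2(3H)-one
Product: 19 (4aR,5R,6S)-5-(2,2-dimethyl-1,3-dioxolan-4-yl)-1,1,5,6-tetramethyl-3,4,4a,5,6,7-hexahydronaphthalen-2(1H)-one, via (4aR,5R,6S)-5-(2,2-dimethyl-1,3-dioxolan-4-yl)-1,5,6-trimethyl-3,4,4a,5,6,7-hexahydronaphthalen-2(1H)-one 18 (not isolated)
Conditions: t-BuOK (3 equiv), t-BuOH/THF, rt; MeI (6 equiv), 0 °C to rt
Reagents that add atoms: iodomethane, CI
Why: This deconjugative double α-alkylation runs through the thermodynamic heteroannular 3,5(6)-dienolate, so both methyls enter at C4 and the alkene ends at C5=C6, while the tertiary H-10 next to quaternary C9 is expected to be the less readily removed γ-proton, so C10 should be retained.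

**Step 13**
Reactants: 19 (4aR,5R,6S)-5-(2,2-dimethyl-1,3-dioxolan-4-yl)-1,1,5,6-tetramethyl-3,4,4a,5,6,7-hexahydronaphthalen-2(1H)-one
Product: 21 4-[(1R,2S,8aR)-1,2,5,5-tetramethyl-1,2,3,5,6,7,8,8a-octahydronaphthalen-1-yl]-2,2-dimethyl-1,3-dioxolane, via the hydrazone of 19 20 (not isolated)
Conditions: N2H4·H2O, KOH, diethylene glycol, 130 °C, then distil to 200–210 °C, Ar
Reagents that add atoms: hydrazine, NN (its atoms stay only in 20)
Why: The Wolff–Kishner reduction (Huang-Minlon procedure) is the standard way to remove hindered 4,4-dimethyl-3-ketones, quaternary C4 stops the alkene from moving into conjugation, and the acetonide is inert to base.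

**Step 14**
Reactants: 21 4-[(1R,2S,8aR)-1,2,5,5-tetramethyl-1,2,3,5,6,7,8,8a-octahydronaphthalen-1-yl]-2,2-dimethyl-1,3-dioxolane
Product: 23 (1R,2S,8aR)-1,2,5,5-tetramethyl-1,2,3,5,6,7,8,8a-octahydronaphthalene-1-carbaldehyde, via 1-[(1R,2S,8aR)-1,2,5,5-tetramethyl-1,2,3,5,6,7,8,8a-octahydronaphthalen-1-yl]ethane-1,2-diol 22 (not isolated)
Conditions: H5IO6 (2 equiv), EtOAc, rt
Reagents that add atoms: none
Why: Periodic acid first hydrolyses the terminal acetonide and then cleaves the glycol (Malaprade reaction), a sequence that does not touch the hindered trisubstituted alkene or the non-enolisable aldehyde.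

**Step 15**
Reactants: 23 (1R,2S,8aR)-1,2,5,5-tetramethyl-1,2,3,5,6,7,8,8a-octahydronaphthalene-1-carbaldehyde; 24 1,2,4,5-tetramethoxybenzene
Product: 26 [(1R,2S,8aR)-1,2,5,5-tetramethyl-1,2,3,5,6,7,8,8a-octahydronaphthalen-1-yl](2,3,5,6-tetramethoxyphenyl)methanol (carbinol epimers), via (2,3,5,6-tetramethoxyphenyl)lithium 25 (not isolated)
Conditions: 24, n-BuLi, TMEDA, THF, 0 °C to rt; then 23, −78 to 0 °C; H2O
Reagents that add atoms: n-butyllithium, [Li]CCCC (lithium in 25 only)
Why: Directed ortho-lithiation between two methoxy groups is followed by 1,2-addition to an aldehyde that cannot enolise, and the carbinol centre is removed in step 17.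

**Step 16**
Reactants: 26 [(1R,2S,8aR)-1,2,5,5-tetramethyl-1,2,3,5,6,7,8,8a-octahydronaphthalen-1-yl](2,3,5,6-tetramethoxyphenyl)methanol
Product: 28 O-{[(1R,2S,8aR)-1,2,5,5-tetramethyl-1,2,3,5,6,7,8,8a-octahydronaphthalen-1-yl](2,3,5,6-tetramethoxyphenyl)methyl} S-methyl carbonodithioate, via the sodium O-alkyl carbonodithioate 27 (not isolated)
Conditions: NaH, imidazole (cat.), THF, 0 °C to rt; CS2; MeI
Reagents that add atoms: sodium hydride, [Na+].[H-] (sodium in 27 only); carbon disulfide, S=C=S; iodomethane, CI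
Why: In this xanthate formation the small electrophile CS2 reaches even this crowded alkoxide, and Chugaev elimination is impossible because neither neighbour of C11 carries a hydrogen.

**Step 17**
Reactants: 28 O-{[(1R,2S,8aR)-1,2,5,5-tetramethyl-1,2,3,5,6,7,8,8a-octahydronaphthalen-1-yl](2,3,5,6-tetramethoxyphenyl)methyl} S-methyl carbonodithioate
Product: 29 3-{[(1R,2S,8aS)-1,2,5,5-tetramethyl-1,2,3,5,6,7,8,8a-octahydronaphthalen-1-yl]methyl}-1,2,4,5-tetramethoxybenzene
Conditions: n-Bu3SnH, AIBN (cat.), toluene, 110 °C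
Reagents that add atoms: none
Why: This Barton–McCombie deoxygenation goes through a benzylic radical, which avoids the cationic cyclisation onto C5=C6 that ionic reduction would invite, and no stereocentre is touched (the 8a descriptor changes only through CIP priorities).

**Step 18**
Reactants: 29 3-{[(1R,2S,8aS)-1,2,5,5-tetramethyl-1,2,3,5,6,7,8,8a-octahydronaphthalen-1-yl]methyl}-1,2,4,5-tetramethoxybenzene
Product: 30 2,5-dimethoxy-3-{[(1R,2S,8aS)-1,2,5,5-tetramethyl-1,2,3,5,6,7,8,8a-octahydronaphthalen-1-yl]methyl}cyclohexa-2,5-diene-1,4-dione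
Conditions: (NH4)2Ce(NO3)6 (2.5 equiv), MeCN/H2O, 0 °C
Reagents that add atoms: water, O
Why: In this CAN oxidative demethylation the two para-related OMe pairs are equivalent by symmetry, so a single p-quinone forms and is separated from any o-quinone, while the isolated alkene is not oxidised.

**Step 19**
Reactants: 30 2,5-dimethoxy-3-{[(1R,2S,8aS)-1,2,5,5-tetramethyl-1,2,3,5,6,7,8,8a-octahydronaphthalen-1-yl]methyl}cyclohexa-2,5-diene-1,4-dione
Product: 31 2-hydroxy-5-methoxy-3-{[(1R,2S,8aS)-1,2,5,5-tetramethyl-1,2,3,5,6,7,8,8a-octahydronaphthalen-1-yl]methyl}cyclohexa-2,5-diene-1,4-dione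
Conditions: 2 M aq KOH, MeOH, rt to 40 °C; then 1 M HCl
Reagents that add atoms: potassium hydroxide, [K+].[OH-]
Why: In this saponification of a vinylogous ester by addition–elimination the C2 methoxy group is twisted out of conjugation by the bulky neighbour and is the more ester-like, and the resulting quinone anion shuts down attack on the second methoxy group.

**Step 20**
Reactants: 31 2-hydroxy-5-methoxy-3-{[(1R,2S,8aS)-1,2,5,5-tetramethyl-1,2,3,5,6,7,8,8a-octahydronaphthalen-1-yl]methyl}cyclohexa-2,5-diene-1,4-dione; 32 (2S)-2-methylbutan-1-amine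
Product: 33 nakijiquinone J
Conditions: 32 (3 equiv), EtOH, rt to 40 °C; wash with pH 4 buffer
Reagents that add atoms: none
Why: The amine converts the only remaining vinylogous ester carbon (C5) into a vinylogous amide by addition–elimination, and its own stereocentre, β to nitrogen, is not involved.

**Compound list**
1 | propanal | CCC=O | starting material
2 | but-3-en-2-one | C=CC(C)=O | starting material
3 | (2S)-2-methyl-5-oxohexanal | CC(=O)CC[C@@H](C=O)C | intermediate
4 | (4S)-3-hydroxy-4-methylcyclohexan-1-one | OC1CC(=O)CC[C@@H]1C | intermediate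
5 | (4S)-4-methylcyclohex-2-en-1-one | C1=CC(=O)CC[C@@H]1C | intermediate
6 | [(3R,4S)-3,4-dimethylcyclohex-1-en-1-yl]oxy(trimethyl)silane | C[C@H]1C=C(O[Si](C)(C)C)CC[C@@H]1C | intermediate
7 | (4S)-3,4-dimethylcyclohex-2-en-1-one | CC1=CC(=O)CC[C@@H]1C | intermediate
8 | [(3R,4S)-3-ethenyl-3,4-dimethylcyclohex-1-en-1-yl]oxy(trimethyl)silane | C=C[C@@]1(C)C=C(O[Si](C)(C)C)CC[C@@H]1C | intermediate
9 | (3R,4S)-3-ethenyl-2-(hydroxymethyl)-3,4-dimethylcyclohexan-1-one | C=C[C@@]1(C)C(CO)C(=O)CC[C@@H]1C | intermediate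
10 | [(2R,3S)-2-ethenyl-2,3-dimethyl-6-oxocyclohexyl]methyl methanesulfonate | C=C[C@@]1(C)C(COS(C)(=O)=O)C(=O)CC[C@@H]1C | intermediate
11 | (3R,4S)-3-ethenyl-3,4-dimethyl-2-methylidenecyclohexan-1-one | C=C[C@@]1(C)C(=C)C(=O)CC[C@@H]1C | intermediate
12 | methyl 3-oxobutanoate | CC(=O)CC(=O)OC | starting material
13 | methyl 2-{[(1S,2R,3S)-2-ethenyl-2,3-dimethyl-6-oxocyclohexyl]methyl}-3-oxobutanoate | C=C[C@@]1(C)[C@H](CC(C(C)=O)C(=O)OC)C(=O)CC[C@@H]1C | intermediate
14 | methyl (4aR,5R,6S)-5-ethenyl-5,6-dimethyl-2-oxo-2,3,4,4a,5,6,7,8-octahydronaphthalene-3-carboxylate | C=C[C@@]2(C)[C@@H]3CC(C(=O)OC)C(=O)C=C3CC[C@@H]2C | intermediate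
15 | (4aR,5R,6S)-5-ethenyl-5,6-dimethyl-4,4a,5,6,7,8-hexahydronaphthalen-2(3H)-one | C=C[C@@]2(C)[C@@H]3CCC(=O)C=C3CC[C@@H]2C | intermediate
16 | (4aR,5R,6S)-5-(1,2-dihydroxyethyl)-5,6-dimethyl-4,4a,5,6,7,8-hexahydronaphthalen-2(3H)-one | OCC(O)[C@@]2(C)[C@@H]3CCC(=O)C=C3CC[C@@H]2C | intermediate
17 | (4aR,5R,6S)-5-(2,2-dimethyl-1,3-dioxolan-4-yl)-5,6-dimethyl-4,4a,5,6,7,8-hexahydronaphthalen-2(3H)-one | CC1(C)OCC(O1)[C@@]2(C)[C@@H]3CCC(=O)C=C3CC[C@@H]2C | intermediate
18 | (4aR,5R,6S)-5-(2,2-dimethyl-1,3-dioxolan-4-yl)-1,5,6-trimethyl-3,4,4a,5,6,7-hexahydronaphthalen-2(1H)-one | CC1(C)OCC(O1)[C@@]2(C)[C@@H]3CCC(=O)C(C)C3=CC[C@@H]2C | intermediate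
19 | (4aR,5R,6S)-5-(2,2-dimethyl-1,3-dioxolan-4-yl)-1,1,5,6-tetramethyl-3,4,4a,5,6,7-hexahydronaphthalen-2(1H)-one | CC1(C)OCC(O1)[C@@]2(C)[C@@H]3CCC(=O)C(C)(C)C3=CC[C@@H]2C | intermediate
20 | hydrazone of 19 | CC1(C)OCC(O1)[C@@]2(C)[C@@H]3CCC(=NN)C(C)(C)C3=CC[C@@H]2C | intermediate
21 | 4-[(1R,2S,8aR)-1,2,5,5-tetramethyl-1,2,3,5,6,7,8,8a-octahydronaphthalen-1-yl]-2,2-dimethyl-1,3-dioxolane | CC1(C)OCC(O1)[C@@]2(C)[C@@H]3CCCC(C)(C)C3=CC[C@@H]2C | intermediate
22 | 1-[(1R,2S,8aR)-1,2,5,5-tetramethyl-1,2,3,5,6,7,8,8a-octahydronaphthalen-1-yl]ethane-1,2-diol | OCC(O)[C@@]2(C)[C@@H]3CCCC(C)(C)C3=CC[C@@H]2C | intermediate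
23 | (1R,2S,8aR)-1,2,5,5-tetramethyl-1,2,3,5,6,7,8,8a-octahydronaphthalene-1-carbaldehyde | O=C[C@@]2(C)[C@@H]3CCCC(C)(C)C3=CC[C@@H]2C | intermediate
24 | 1,2,4,5-tetramethoxybenzene | COc1cc(OC)c(OC)cc1OC | starting material
25 | (2,3,5,6-tetramethoxyphenyl)lithium | [Li]c1c(OC)c(OC)cc(OC)c1OC | intermediate
26 | [(1R,2S,8aR)-1,2,5,5-tetramethyl-1,2,3,5,6,7,8,8a-octahydronaphthalen-1-yl](2,3,5,6-tetramethoxyphenyl)methanol | OC(c1c(OC)c(OC)cc(OC)c1OC)[C@@]2(C)[C@@H]3CCCC(C)(C)C3=CC[C@@H]2C | intermediate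
27 | sodium O-alkyl carbonodithioate of 26 | [Na+].[S-]C(=S)OC(c1c(OC)c(OC)cc(OC)c1OC)[C@@]2(C)[C@@H]3CCCC(C)(C)C3=CC[C@@H]2C | intermediate
28 | S-methyl xanthate of 26 | CSC(=S)OC(c1c(OC)c(OC)cc(OC)c1OC)[C@@]2(C)[C@@H]3CCCC(C)(C)C3=CC[C@@H]2C | intermediate
29 | 3-{[(1R,2S,8aS)-1,2,5,5-tetramethyl-1,2,3,5,6,7,8,8a-octahydronaphthalen-1-yl]methyl}-1,2,4,5-tetramethoxybenzene | COc1cc(OC)c(OC)c(C[C@@]2(C)[C@@H]3CCCC(C)(C)C3=CC[C@@H]2C)c1OC | intermediate
30 | 2,5-dimethoxy-3-{[(1R,2S,8aS)-1,2,5,5-tetramethyl-1,2,3,5,6,7,8,8a-octahydronaphthalen-1-yl]methyl}cyclohexa-2,5-diene-1,4-dione | COC1=CC(=O)C(OC)=C(C[C@@]2(C)[C@@H]3CCCC(C)(C)C3=CC[C@@H]2C)C1=O | intermediate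
31 | 2-hydroxy-5-methoxy-3-{[(1R,2S,8aS)-1,2,5,5-tetramethyl-1,2,3,5,6,7,8,8a-octahydronaphthalen-1-yl]methyl}cyclohexa-2,5-diene-1,4-dione | COC1=CC(=O)C(O)=C(C[C@@]2(C)[C@@H]3CCCC(C)(C)C3=CC[C@@H]2C)C1=O | intermediate
32 | (2S)-2-methylbutan-1-amine | CC[C@H](C)CN | starting material
33 | nakijiquinone J | CC[C@H](C)CNC1=CC(=O)C(O)=C(C[C@@]2(C)[C@@H]3CCCC(C)(C)C3=CC[C@@H]2C)C1=O | target

**Step count:** 20 steps in total. The longest linear sequence is 20 steps (1/2 to 33). Compounds 12, 24 and 32 enter as purchased materials.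

**Three steps most likely to fail, each with a fallback**

Step 12 (gem-dimethylation). The risks are competing removal of H-10, which would give the Δ5(10) isomer, and over-methylation at C-2. The fallback sets out from 17 and comes back at 19.
- Soft enolisation with TMSOTf/Et3N (CH2Cl2, 0 °C) gives the isolable heteroannular dienol ether {[(4aR,5R,6S)-5-(2,2-dimethyl-1,3-dioxolan-4-yl)-5,6-dimethyl-3,4,4a,5,6,7-hexahydronaphthalen-2-yl]oxy}(trimethyl)silane F3. Its double-bond positions can be checked and it can be purified.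
- MeLi in THF releases the lithium 3,5(6)-dienolate under aprotic, non-equilibrating conditions, and MeI gives 18, which is isolated here.
- KH in THF removes the doubly activated H-4 of 18, and MeI gives 19.
- The conjugated enone is never regenerated in this sequence, so H-10 never becomes acidic.

Step 6 (hydroxymethylation). The risk is that the crowded silyl enol ether is hydrolysed in the aqueous medium faster than it forms the C–C bond, which would lose the regiochemical information. The fallback sets out from 8 and comes back at 11.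
- A Mannich reaction with dimethyl(methylidene)ammonium iodide (CH2Cl2, rt, basic work-up) gives (3R,4S)-2-[(dimethylamino)methyl]-3-ethenyl-3,4-dimethylcyclohexan-1-one F1.
- MeI converts it into 1-[(2R,3S)-2-ethenyl-2,3-dimethyl-6-oxocyclohexyl]-N,N,N-trimethylmethanaminium iodide F2.
- Aqueous NaHCO3/CH2Cl2 then triggers Hofmann-type elimination to 11, bypassing 9 and 10.

Step 19 (regioselective saponification). The risk is that the wrong methoxy group, or both, is hydrolysed. The fallback sets out from 30 and comes back at 33, with the order of the two substitutions reversed.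
- Amine 32 (1.2 equiv, EtOH, rt) attacks the sterically open C-5 and gives 2-methoxy-5-{[(2S)-2-methylbutyl]amino}-3-{[(1R,2S,8aS)-1,2,5,5-tetramethyl-1,2,3,5,6,7,8,8a-octahydronaphthalen-1-yl]methyl}cyclohexa-2,5-diene-1,4-dione F4.
- The only methoxy group left, at C-2, is then hydrolysed (aq KOH/MeOH, 50 °C, then HCl) to give 33.

**Further compounds**
F1 | step 6 | (3R,4S)-2-[(dimethylamino)methyl]-3-ethenyl-3,4-dimethylcyclohexan-1-one | C=C[C@@]1(C)C(CN(C)C)C(=O)CC[C@@H]1C
F2 | step 6 | 1-[(2R,3S)-2-ethenyl-2,3-dimethyl-6-oxocyclohexyl]-N,N,N-trimethylmethanaminium iodide | C=C[C@@]1(C)C(C[N+](C)(C)C)C(=O)CC[C@@H]1C.[I-]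
F3 | step 12 | {[(4aR,5R,6S)-5-(2,2-dimethyl-1,3-dioxolan-4-yl)-5,6-dimethyl-3,4,4a,5,6,7-hexahydronaphthalen-2-yl]oxy}(trimethyl)silane | CC1(C)OCC(O1)[C@@]2(C)[C@@H]3CCC(O[Si](C)(C)C)=CC3=CC[C@@H]2C
F4 | step 19 | 2-methoxy-5-{[(2S)-2-methylbutyl]amino}-3-{[(1R,2S,8aS)-1,2,5,5-tetramethyl-1,2,3,5,6,7,8,8a-octahydronaphthalen-1-yl]methyl}cyclohexa-2,5-diene-1,4-dione | CC[C@H](C)CNC1=CC(=O)C(OC)=C(C[C@@]2(C)[C@@H]3CCCC(C)(C)C3=CC[C@@H]2C)C1=O
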